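The rate constants are made up, and the outcome is calculated.

- Before trusting a printed percentage for green, we look at its neighbours grey and ochre: same charge and time, colder and hotter, with the intermediate perhaps low in either for opposite reasons.

| setting | ochre | green | grey | violet |
|---|---|---|---|---|
| substrate | 0.73 M | 0.73 M | 0.73 M | 0.73 M |
| temperature | 60 °C | 45 °C | 30 °C |  |
| time | 2.0 min | 2.0 min | 2.0 min | 2.0 min |
| remark |  |  |  | at 30 °C until 80 s, from then on at 60 °C |

* which flask leads in amount of intermediate, in percent of the substrate charged ("all alike" within 1.5 percentage points) (ochre / green / grey / violet / all alike)
* how much intermediate is there at the end, in percent of the substrate charged: ochre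
* how much intermediate is there at the end, in percent of the substrate charged: green
* how much intermediate is there at the end, in percent of the substrate charged: grey
* how much intermediate is there at the end, in percent of the substrate charged: violet

    intermediate → target (k1 = 0.066 s⁻¹, Ea1 = 93.0 kJ mol⁻¹)
    crystals ⇌ target, rate k2*(cs2 - [target]) while solid is left; crystals form when [target] > cs2 (cs2 = 33 mM, k2 = 0.36 s⁻¹)
    substrate → intermediate (k3 = 0.016 s⁻¹, Ea3 = 84.0 kJ mol⁻¹)
    substrate ⇌ dormant form (K4 = 1.8, k4 = 0.0062 s⁻¹, Ea4 = 83.0 kJ mol⁻¹, ΔH4 = 8.00 kJ mol⁻¹)
    (constants at 60 °C)

- target is meant together with its crystals
- solid, in amounts per volume of the solution: crystals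
- the constants hold at 60 °C; other temperatures follow from the activation energies and enthalpies

- Our zero is the balance, where intermediate is made as fast as it is used: kmake[substrate] = kuse[intermediate], with kmake for substrate → intermediate and kuse for intermediate → target.
- So we first ask which numbers this balance needs in green, taking substrate left as a plain decay by kmake and kpark, the forward step to dormant form.
- The solubility and dissolution coefficient of the crystals can be rough, since target stands in no rate of the intermediate .
- The falling back of dormant form takes 17.3 min in green, longer than the run, so we drop it.
- At 0.00151 s⁻¹, kpark passes a fractional error into the answer times 0.181.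
- At 0.00383 s⁻¹, kmake passes it on times 0.540, since more made also means less substrate.
- At 0.0136 s⁻¹, kuse passes it on in full, so this is the number to know well.
- Now the number: the standing ratio, the usual steady-state ratio, is kmake/kuse at the flask's temperature, the [intermediate]/[substrate] at which made equals used, and in green it is 0.283.
- Our plain decay puts the peak of green at 1.89 min, close to the 2.0 min of the reading, so we may stand on the balance: substrate left 52.7%, intermediate 14.9%.
- The same plain decay puts the peak of ochre at 0.415 min, at about 14.0%, which is less than green, and ochre has 1.58 min to fall from there until the reading.
- Grey makes at most kmake times the time, 9.55%, which is also less than green.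
- We reckon violet no further, so our pick among the steady flasks is green.
- The forecast names green, with ochre 3.14%, green 15.5%, grey 7.75% and violet 11.9%, on the ground that “Crystals and target sit downstream, so they do not affect the intermediate”; for green it stands above our figure.

The flask gives green in the lead: ochre 3.14%, green 15.5%, grey 7.75%, violet 11.9%. In green at 2.00 min, intermediate is made at 0.975 of the rate at which it is used. The standing ratio times the 53% of substrate left there gives 15.0%. In the neighbour, green left until 8.0 min, 11% of substrate remains, the same ratio gives 3.04%, and the reading is 4.29%, more than the balance, so there intermediate is used 1.41 times as fast as it is made.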